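**Retrosynthetic overview**

- The strategy rests on ring A (C4a, C5, C6, C7, C8, C8a), a pentasubstituted phloroglucinol ring with C5–OH, C6–geranyl, C7–OH and C8–H. C6 and C7 map onto the two carbons of a geranyl ynol silyl ether, C4a=C8a onto the enone alkene of a preformed chiral dihydropyranone (ring C), C5 onto a diazoketone carbonyl and C8 onto the diazo carbon.
- Last disconnection: the three aryl O–Si bonds (global desilylation).
- Key disconnection: ring A, by a photo-Wolff, [2+2], 4π-opening, 6π-closure benzannulation of a pyranonyl diazoketone with the siloxyalkyne. It forms C8–C8a, C5–C6, C7–C8 and C4a–C5.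
- The diazoketone comes from a pyranone-6-carboxylic ester. Ring C and the (S) centre at C2 come from an asymmetric vinylogous Mukaiyama aldol and cyclodehydration of 3,5-bis(silyloxy)benzaldehyde with the bis-silyl dienol ether of methyl acetylpyruvate. The siloxyalkyne comes from geranyl bromide via a skipped enyne and acetylide oxygenation.
- Ring order: ring B is purchased, ring C is closed in step 5, ring A is closed in step 8.

Key step: step 8

Remark: flavanone numbering is used (O1, C2, C3, C4, C4a, C5–C8, C8a); ring A is the benzo ring, ring B the 2-aryl group, ring C the pyranone.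

Remark: the aryl hydroxyls are carried as TIPS ethers (not TBS), because aryl TIPS ethers tolerate the Lewis acid, TFA and tin hydroxide steps and all three silyl groups then fall together at the end.

Remark: the sense of induction in step 5 is assigned by analogy with BINOL–Ti(OiPr)4-catalysed additions of silyl dienol ethers to aromatic aldehydes; if the opposite sense is found, (R)-BINOL is used instead.

**Route**

Step 1
Reactants: 1 geranyl bromide; 2 ethynylmagnesium bromide (HC≡CMgBr)
Product: 3 (4E)-5,9-dimethyldeca-4,8-dien-1-yne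
Conditions: HC≡CMgBr (3 equiv), CuCl (5 mol %), THF, 0 → 50 °C
Reagents that add atoms: none
Why: Copper-catalysed SN2 coupling of an alkynyl Grignard reagent with a primary allylic bromide, in which attack at the unhindered α-carbon keeps the (E)-alkene and excess acetylide suppresses double alkylation.

Step 2
Reactants: 3 (4E)-5,9-dimethyldeca-4,8-dien-1-yne
Product: 6 triisopropyl{[(4E)-5,9-dimethyldeca-4,8-dien-1-yn-1-yl]oxy}silane, via lithium acetylide 4 (not isolated), via lithium ynolate 5 (not isolated)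
Conditions: LiN(SiMe3)2, THF, −78 °C; t-BuOOLi (from t-BuOOH and LiN(SiMe3)2), −78 → 0 °C; TIPSOTf, −78 °C
Reagents that add atoms: tert-butyl hydroperoxide, CC(C)(C)OO; triisopropylsilyl trifluoromethanesulfonate, CC(C)[Si](C(C)C)(C(C)C)OS(=O)(=O)C(F)(F)F
Why: Acetylide oxygenation by lithium tert-butyl peroxide followed by ynolate O-silylation with a hard silyl triflate should give the isolable TIPS ynol ether, the terminal C–H being far more acidic than the allylic–propargylic CH2 so that the skipped enyne is not isomerised.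

Step 3
Reactants: 7 3,5-dihydroxybenzaldehyde
Product: 8 3,5-bis(triisopropylsilyloxy)benzaldehyde
Conditions: TIPSCl, imidazole, DMF, rt
Reagents that add atoms: triisopropylsilyl chloride, CC(C)[Si](Cl)(C(C)C)C(C)C
Why: Imidazole-promoted O-silylation of both phenols, a standard protection that leaves the aldehyde untouched.

Step 4
Reactants: 9 methyl 2,4-dioxopentanoate
Product: 10 methyl (2Z)-2,4-bis(trimethylsilyloxy)penta-2,4-dienoate
Conditions: TMSOTf (2.2 equiv), Et3N (2.5 equiv), Et2O, 0 °C → rt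
Reagents that add atoms: trimethylsilyl trifluoromethanesulfonate, C[Si](C)(C)OS(=O)(=O)C(F)(F)F
Why: Double soft enolisation and O-silylation (silyl triflate with amine base) turns the internal enol and the terminal methyl ketone into the bis-silyl dienol ether, the only diene possible because C5 holds the sole remaining enolisable hydrogens (the C2=C3 geometry is lost in step 5 and is of no consequence).

Step 5
Reactants: 8 3,5-bis(triisopropylsilyloxy)benzaldehyde; 10 methyl (2Z)-2,4-bis(trimethylsilyloxy)penta-2,4-dienoate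
Product: 12 methyl (2S)-2-[3,5-bis(triisopropylsilyloxy)phenyl]-4-oxo-3,4-dihydro-2H-pyran-6-carboxylate, via silylated aldol adduct 11 (not isolated)
Conditions: Ti(OiPr)4 (10 mol %), (S)-BINOL (20 mol %), 4 Å MS, Et2O, −20 °C; then TFA, CH2Cl2, 0 °C → rt
Reagents that add atoms: none
Why: Catalytic enantioselective vinylogous Mukaiyama aldol addition (a formal hetero-Diels–Alder reaction) of the terminal enol ether carbon to the aldehyde, with the (S)-BINOL titanium complex directing attack to the Si face to set C2 as (S), after which TFA removes the silyl groups and effects hemiketalisation and dehydration to the conjugated dihydropyranone without breaking the C2–O bond.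

Step 6
Reactants: 12 methyl (2S)-2-[3,5-bis(triisopropylsilyloxy)phenyl]-4-oxo-3,4-dihydro-2H-pyran-6-carboxylate
Product: 13 (2S)-2-[3,5-bis(triisopropylsilyloxy)phenyl]-4-oxo-3,4-dihydro-2H-pyran-6-carboxylic acid
Conditions: Me3SnOH (3 equiv), ClCH2CH2Cl, 60 °C; 1 M HCl wash
Reagents that add atoms: trimethyltin hydroxide, C[Sn](C)(C)O
Why: Trimethyltin hydroxide-mediated ester hydrolysis runs under nearly neutral conditions, so the aryl silyl ethers should survive and C3 is not enolised, which avoids racemisation of C2 by retro-oxa-Michael ring opening.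

Step 7
Reactants: 13 (2S)-2-[3,5-bis(triisopropylsilyloxy)phenyl]-4-oxo-3,4-dihydro-2H-pyran-6-carboxylic acid
Product: 15 (2S)-6-(2-diazoacetyl)-2-[3,5-bis(triisopropylsilyloxy)phenyl]-2,3-dihydro-4H-pyran-4-one, via acid chloride 14 (not isolated)
Conditions: Me2C=C(Cl)NMe2, CH2Cl2, 0 °C → rt; then CH2N2 (1.3 equiv), Et3N (1.1 equiv), Et2O, −20 °C; AcOH quench
Reagents that add atoms: diazomethane, C=[N+]=[N-]
Why: Acylation of diazomethane by an acid chloride (the diazoketone-forming stage of the Arndt–Eistert sequence), kept neutral by an α-chloroenamine chlorinating agent and by Et3N as HCl scavenger, should outpace dipolar cycloaddition of the small excess of CH2N2 to the donor-substituted enone alkene at −20 °C, and the acid chloride has no α-hydrogen from which a ketene could form.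

Step 8
Reactants: 15 (2S)-6-(2-diazoacetyl)-2-[3,5-bis(triisopropylsilyloxy)phenyl]-2,3-dihydro-4H-pyran-4-one; 6 triisopropyl{[(4E)-5,9-dimethyldeca-4,8-dien-1-yn-1-yl]oxy}silane
Product: 20 (2S)-2-[3,5-bis(triisopropylsilyloxy)phenyl]-6-[(2E)-3,7-dimethylocta-2,6-dien-1-yl]-5-hydroxy-7-(triisopropylsilyloxy)-2,3-dihydro-4H-chromen-4-one, via vinylketene 16 (not isolated), via cyclobutenone 17 (not isolated), via dienylketene 18 (not isolated), via cyclohexadienone 19 (not isolated)
Conditions: 6 (1.5 equiv), hν (450 nm LED), ClCH2CH2Cl, rt; then 80 °C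
Reagents that add atoms: none
Why: Excitation of the diazo n–π* band at 450 nm, where neither the vinylogous-ester enone nor the alkenes absorb, expels N2 and triggers a Wolff rearrangement in which C8a migrates to the diazo carbon (C8) to give vinylketene 16, whose carbonyl carbon is the future C5. The electron-rich ynol ether then adds across the ketene C=C in a polarity-matched [2+2] cycloaddition (geranyl-bearing carbon to the ketene carbonyl carbon, siloxy-bearing carbon to C8) to give cyclobutenone 17, which at 80 °C opens by 4π conrotatory cleavage of C5–C8 to dienylketene 18. Ring A is closed by thermal disrotatory 6π electrocyclisation joining C5 to C4a, and enolisation of cyclohexadienone 19 gives the phenol; this is the diazoketone version of the Danheiser benzannulation with a trialkylsiloxyalkyne. No stereocentre is created: the transient sp3 centres of 17 and 19 are erased on aromatisation, and C2 lies outside the reacting π-array and meets no base, so its (S) configuration should be carried through. The step needs one alkyne orientation, which the ynol ether polarity fixes so that geranyl can only end at C6 next to C5–OH, and closure onto C4a and not onto the C4 carbonyl oxygen is enforced because C4 is held trans to the ketene arm across the ring alkene.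

Step 9
Reactants: 20 (2S)-2-[3,5-bis(triisopropylsilyloxy)phenyl]-6-[(2E)-3,7-dimethylocta-2,6-dien-1-yl]-5-hydroxy-7-(triisopropylsilyloxy)-2,3-dihydro-4H-chromen-4-one
Product: 21 schizolaenone C, (2S)-2-(3,5-dihydroxyphenyl)-6-[(2E)-3,7-dimethylocta-2,6-dien-1-yl]-5,7-dihydroxy-2,3-dihydro-4H-chromen-4-one
Conditions: TBAF/AcOH (1:1, 3.5 equiv), THF, 0 °C → rt
Reagents that add atoms: none
Why: Fluoride-mediated desilylation of the three aryl O–Si bonds, buffered with acetic acid so that no phenoxide or enolate opens ring C by retro-oxa-Michael reaction and racemises C2, and free of strong acid that would cyclise the geranyl chain onto the flanking phenols.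

**Compound list**

1 | geranyl bromide, (2E)-1-bromo-3,7-dimethylocta-2,6-diene | CC(C)=CCC/C(C)=C/CBr | starting material
2 | ethynylmagnesium bromide | C#C[Mg]Br | starting material
3 | (4E)-5,9-dimethyldeca-4,8-dien-1-yne | CC(C)=CCC/C(C)=C/CC#C | intermediate
4 | lithium (4E)-5,9-dimethyldeca-4,8-dien-1-yn-1-ide (lithium acetylide, not isolated) | CC(C)=CCC/C(C)=C/CC#C[Li] | intermediate
5 | lithium (4E)-5,9-dimethyldeca-4,8-dien-1-yn-1-olate (lithium ynolate, not isolated) | CC(C)=CCC/C(C)=C/CC#CO[Li] | intermediate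
6 | triisopropyl{[(4E)-5,9-dimethyldeca-4,8-dien-1-yn-1-yl]oxy}silane (geranyl TIPS ynol ether) | CC(C)=CCC/C(C)=C/CC#CO[Si](C(C)C)(C(C)C)C(C)C | intermediate
7 | 3,5-dihydroxybenzaldehyde | O=Cc1cc(O)cc(O)c1 | starting material
8 | 3,5-bis(triisopropylsilyloxy)benzaldehyde | O=Cc1cc(O[Si](C(C)C)(C(C)C)C(C)C)cc(O[Si](C(C)C)(C(C)C)C(C)C)c1 | intermediate
9 | methyl 2,4-dioxopentanoate | COC(=O)C(=O)CC(C)=O | starting material
10 | methyl (2Z)-2,4-bis(trimethylsilyloxy)penta-2,4-dienoate | C=C(O[Si](C)(C)C)/C=C(\O[Si](C)(C)C)C(=O)OC | intermediate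
11 | methyl (2Z,6S)-6-[3,5-bis(triisopropylsilyloxy)phenyl]-4-oxo-2,6-bis(trimethylsilyloxy)hex-2-enoate (aldol adduct, not isolated) | COC(=O)/C(O[Si](C)(C)C)=C/C(=O)C[C@@H](c1cc(O[Si](C(C)C)(C(C)C)C(C)C)cc(O[Si](C(C)C)(C(C)C)C(C)C)c1)O[Si](C)(C)C | intermediate
12 | methyl (2S)-2-[3,5-bis(triisopropylsilyloxy)phenyl]-4-oxo-3,4-dihydro-2H-pyran-6-carboxylate | COC(=O)C1=CC(=O)C[C@@H](c2cc(O[Si](C(C)C)(C(C)C)C(C)C)cc(O[Si](C(C)C)(C(C)C)C(C)C)c2)O1 | intermediate
13 | (2S)-2-[3,5-bis(triisopropylsilyloxy)phenyl]-4-oxo-3,4-dihydro-2H-pyran-6-carboxylic acid | OC(=O)C1=CC(=O)C[C@@H](c2cc(O[Si](C(C)C)(C(C)C)C(C)C)cc(O[Si](C(C)C)(C(C)C)C(C)C)c2)O1 | intermediate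
14 | (2S)-2-[3,5-bis(triisopropylsilyloxy)phenyl]-4-oxo-3,4-dihydro-2H-pyran-6-carbonyl chloride (not isolated) | ClC(=O)C1=CC(=O)C[C@@H](c2cc(O[Si](C(C)C)(C(C)C)C(C)C)cc(O[Si](C(C)C)(C(C)C)C(C)C)c2)O1 | intermediate
15 | (2S)-6-(2-diazoacetyl)-2-[3,5-bis(triisopropylsilyloxy)phenyl]-2,3-dihydro-4H-pyran-4-one | [N-]=[N+]=CC(=O)C1=CC(=O)C[C@@H](c2cc(O[Si](C(C)C)(C(C)C)C(C)C)cc(O[Si](C(C)C)(C(C)C)C(C)C)c2)O1 | intermediate
16 | (2S)-2-[3,5-bis(triisopropylsilyloxy)phenyl]-6-(2-oxoethenyl)-2,3-dihydro-4H-pyran-4-one (vinylketene, not isolated) | O=C=CC1=CC(=O)C[C@@H](c2cc(O[Si](C(C)C)(C(C)C)C(C)C)cc(O[Si](C(C)C)(C(C)C)C(C)C)c2)O1 | intermediate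
17 | 2-[(2E)-3,7-dimethylocta-2,6-dien-1-yl]-4-{(2S)-2-[3,5-bis(triisopropylsilyloxy)phenyl]-4-oxo-3,4-dihydro-2H-pyran-6-yl}-3-(triisopropylsilyloxy)cyclobut-2-en-1-one (both C4 epimers, not isolated) | O=C1C(C/C=C(\C)CCC=C(C)C)=C(O[Si](C(C)C)(C(C)C)C(C)C)C1C2=CC(=O)C[C@@H](c3cc(O[Si](C(C)C)(C(C)C)C(C)C)cc(O[Si](C(C)C)(C(C)C)C(C)C)c3)O2 | intermediate
18 | (3E)-2-[(2E)-3,7-dimethylocta-2,6-dien-1-yl]-4-{(2S)-2-[3,5-bis(triisopropylsilyloxy)phenyl]-4-oxo-3,4-dihydro-2H-pyran-6-yl}-3-(triisopropylsilyloxy)buta-1,3-dien-1-one (dienylketene, ketene arm and pyranonyl cis, not isolated) | O=C=C(C/C=C(\C)CCC=C(C)C)/C(O[Si](C(C)C)(C(C)C)C(C)C)=C\C1=CC(=O)C[C@@H](c2cc(O[Si](C(C)C)(C(C)C)C(C)C)cc(O[Si](C(C)C)(C(C)C)C(C)C)c2)O1 | intermediate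
19 | (2S)-2-[3,5-bis(triisopropylsilyloxy)phenyl]-6-[(2E)-3,7-dimethylocta-2,6-dien-1-yl]-7-(triisopropylsilyloxy)-2,3-dihydro-4H-chromene-4,5(4aH)-dione (keto tautomer, C4a unspecified, not isolated) | O=C1C(C/C=C(\C)CCC=C(C)C)=C(O[Si](C(C)C)(C(C)C)C(C)C)C=C2C1C(=O)C[C@@H](c3cc(O[Si](C(C)C)(C(C)C)C(C)C)cc(O[Si](C(C)C)(C(C)C)C(C)C)c3)O2 | intermediate
20 | (2S)-2-[3,5-bis(triisopropylsilyloxy)phenyl]-6-[(2E)-3,7-dimethylocta-2,6-dien-1-yl]-5-hydroxy-7-(triisopropylsilyloxy)-2,3-dihydro-4H-chromen-4-one | CC(C)=CCC/C(C)=C/Cc1c(O[Si](C(C)C)(C(C)C)C(C)C)cc2c(c1O)C(=O)C[C@@H](c1cc(O[Si](C(C)C)(C(C)C)C(C)C)cc(O[Si](C(C)C)(C(C)C)C(C)C)c1)O2 | intermediate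
21 | schizolaenone C, (2S)-2-(3,5-dihydroxyphenyl)-6-[(2E)-3,7-dimethylocta-2,6-dien-1-yl]-5,7-dihydroxy-2,3-dihydro-4H-chromen-4-one | CC(C)=CCC/C(C)=C/Cc1c(O)cc2c(c1O)C(=O)C[C@@H](c1cc(O)cc(O)c1)O2 | target

**Step count and risks**

Total step count: 9 steps. Longest linear sequence: 6 steps (steps 3, 5, 6, 7, 8, 9 from 3,5-dihydroxybenzaldehyde; equally steps 4–9 from methyl 2,4-dioxopentanoate).

Steps most likely to fail:

1. Step 8 (benzannulation). On irradiation the ketocarbene or an excited enone may be diverted before the ketene is intercepted (cyclopropanation of the geranyl alkenes, enone–alkyne photocycloaddition), or the ketene may dimerise. A silyl shift from O7 to O5 would be harmless, since step 9 removes every silyl group. Fallback: light-free generation of the same vinylketene. Setting out from 15, silver-benzoate-catalysed Wolff rearrangement in wet THF (PhCO2Ag, Et3N, THF–H2O, dark; Arndt–Eistert homologation) should give {(2S)-2-[3,5-bis(triisopropylsilyloxy)phenyl]-4-oxo-3,4-dihydro-2H-pyran-6-yl}acetic acid F1. Treatment with Me2C=C(Cl)NMe2 in CH2Cl2 converts it into the corresponding acetyl chloride F2. Slow addition of Et3N to F2 and alkyne 6 in toluene at rt, then heating to 80 °C, should generate vinylketene 16 by dehydrochlorination and carry it through the same [2+2], 4π, 6π sequence, coming back to the route at 20.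

2. Step 7 (diazoketone formation). Diazomethane may add as a 1,3-dipole across the electron-poor C5=C6 alkene of the pyranone (pyrazoline formation) in competition with acylation. Fallback: diazo transfer in place of diazomethane acylation. Setting out from acid chloride 14, Negishi acylation (MeZnCl, Pd(PPh3)4 as the zerovalent palladium catalyst, THF, 0 °C) should give (2S)-6-acetyl-2-[3,5-bis(triisopropylsilyloxy)phenyl]-2,3-dihydro-4H-pyran-4-one F3. Kinetic enolisation of the acetyl group (LiN(SiMe3)2, THF, −78 °C) and trapping with CF3CO2CH2CF3 gives the trifluoroacetyl diketone F4, used crude. Detrifluoroacetylative diazo transfer (MsN3, Et3N, H2O, MeCN, rt) then comes back to the route at 15.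

3. Step 5 (asymmetric aldol and cyclodehydration). The ester-deactivated dienol ether may add sluggishly or with poor facial selectivity, and the benzylic hydroxyl may be eliminated during the acid cyclisation. Fallback: set C2 first and build the dioxo ester afterwards. Setting out from aldehyde 8, a D-proline-catalysed aldol reaction with acetone (acetone/DMSO, rt, Si-face attack) should give (4S)-4-[3,5-bis(triisopropylsilyloxy)phenyl]-4-hydroxybutan-2-one F5. Silylation (TESCl, imidazole, CH2Cl2) gives the triethylsilyl ether F6. Crossed Claisen condensation at the methyl group (LiN(SiMe3)2, THF, −78 °C, then dimethyl oxalate) gives methyl (6S)-6-[3,5-bis(triisopropylsilyloxy)phenyl]-2,4-dioxo-6-(triethylsilyloxy)hexanoate F7. TFA in CH2Cl2 (desilylation, hemiketalisation, dehydration) then comes back to the route at 12.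

**Further compounds**

F1 | step 8 | {(2S)-2-[3,5-bis(triisopropylsilyloxy)phenyl]-4-oxo-3,4-dihydro-2H-pyran-6-yl}acetic acid | OC(=O)CC1=CC(=O)C[C@@H](c2cc(O[Si](C(C)C)(C(C)C)C(C)C)cc(O[Si](C(C)C)(C(C)C)C(C)C)c2)O1
F2 | step 8 | {(2S)-2-[3,5-bis(triisopropylsilyloxy)phenyl]-4-oxo-3,4-dihydro-2H-pyran-6-yl}acetyl chloride | ClC(=O)CC1=CC(=O)C[C@@H](c2cc(O[Si](C(C)C)(C(C)C)C(C)C)cc(O[Si](C(C)C)(C(C)C)C(C)C)c2)O1
F3 | step 7 | (2S)-6-acetyl-2-[3,5-bis(triisopropylsilyloxy)phenyl]-2,3-dihydro-4H-pyran-4-one | CC(=O)C1=CC(=O)C[C@@H](c2cc(O[Si](C(C)C)(C(C)C)C(C)C)cc(O[Si](C(C)C)(C(C)C)C(C)C)c2)O1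
F4 | step 7 | 4,4,4-trifluoro-1-{(2S)-2-[3,5-bis(triisopropylsilyloxy)phenyl]-4-oxo-3,4-dihydro-2H-pyran-6-yl}butane-1,3-dione | O=C(CC(=O)C(F)(F)F)C1=CC(=O)C[C@@H](c2cc(O[Si](C(C)C)(C(C)C)C(C)C)cc(O[Si](C(C)C)(C(C)C)C(C)C)c2)O1
F5 | step 5 | (4S)-4-[3,5-bis(triisopropylsilyloxy)phenyl]-4-hydroxybutan-2-one | CC(=O)C[C@@H](c1cc(O[Si](C(C)C)(C(C)C)C(C)C)cc(O[Si](C(C)C)(C(C)C)C(C)C)c1)O
F6 | step 5 | (4S)-4-[3,5-bis(triisopropylsilyloxy)phenyl]-4-(triethylsilyloxy)butan-2-one | CC(=O)C[C@@H](c1cc(O[Si](C(C)C)(C(C)C)C(C)C)cc(O[Si](C(C)C)(C(C)C)C(C)C)c1)O[Si](CC)(CC)CC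
F7 | step 5 | methyl (6S)-6-[3,5-bis(triisopropylsilyloxy)phenyl]-2,4-dioxo-6-(triethylsilyloxy)hexanoate | COC(=O)C(=O)CC(=O)C[C@@H](c1cc(O[Si](C(C)C)(C(C)C)C(C)C)cc(O[Si](C(C)C)(C(C)C)C(C)C)c1)O[Si](CC)(CC)CC
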